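**Retrosynthetic overview**

1. Target 18 comes from 17 by global hydrogenolysis; 17 comes from esterifying the single free phenol (O5) of tetra-O-benzylcatechin 15 with tribenzylgallic acid 16.
2. 15 comes from 12 via 13: the C4 methylene is made from a temporary C4 ketone, and O5 is unmasked by chelation to that ketone (C5-OBn is peri, C7-OBn is remote).
3. 12 comes from acid 10 by intramolecular Friedel–Crafts acylation (C4–C4a) on the symmetric 3,5-bis(benzyloxy)phenyl ether. This closes ring C, the only ring formed; rings A, B and the galloyl ring are bought.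
4. 10 comes from 3, 4 and 7: the C2–C3 bond by an Evans glycolate syn-aldol, the benzylic C–OAr bond by Mitsunobu inversion.
5. Feature used: C4 of ring C is benzylic to ring A and peri to O5. A carbonyl there allows acylative C4–C4a closure and then distinguishes O5 from O7 before it is reduced away.

Key step: step 5

Assumption: 3,4,5-tris(benzyloxy)benzoic acid (16) is bought instead of being made from gallic acid. The C4 carbinol configuration in 14 is immaterial because C4 becomes CH2.

**Route**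

Step 1
Reactants: 1 (R)-4-benzyl-2-oxazolidinone; 2 (benzyloxy)acetyl chloride
Product: 3 (R)-4-benzyl-3-[(benzyloxy)acetyl]oxazolidin-2-one
Conditions: n-BuLi (1.0 equiv), THF, −78 °C; then 2, −78 → 0 °C
Reagents that add atoms: none
Why: N-acylation of the lithiated oxazolidinone by an acid chloride is the standard loading of an Evans auxiliary and touches no stereocentre.

Step 2
Reactants: 3 (R)-4-benzyl-3-[(benzyloxy)acetyl]oxazolidin-2-one; 4 3,4-bis(benzyloxy)benzaldehyde
Product: 6 (R)-4-benzyl-3-[(2R,3S)-2-(benzyloxy)-3-[3,4-bis(benzyloxy)phenyl]-3-hydroxypropanoyl]oxazolidin-2-one, via Z-configured dibutylboron enolate 5 (not isolated)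
Conditions: n-Bu2BOTf (1.2 equiv), Et3N (1.4 equiv), CH2Cl2, −78 → 0 °C; then 4, −78 → 0 °C; pH 7 buffer, MeOH, 30% H2O2, 0 °C
Reagents that add atoms: dibutylboron triflate, CCCCB(CCCC)OS(=O)(=O)C(F)(F)F (its Bu2B group is carried by intermediate 5 only and is removed in the oxidative work-up)
Why: Evans boron glycolate syn-aldol, in which the Z-enolate reacts through a Zimmerman–Traxler chair on the enolate face not shielded by the (R)-benzyl group of the auxiliary, which should set C2 as R and C3 as S (syn).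

Step 3
Reactants: 6 (R)-4-benzyl-3-[(2R,3S)-2-(benzyloxy)-3-[3,4-bis(benzyloxy)phenyl]-3-hydroxypropanoyl]oxazolidin-2-one; 7 3,5-bis(benzyloxy)phenol
Product: 8 (R)-4-benzyl-3-[(2R,3R)-2-(benzyloxy)-3-[3,4-bis(benzyloxy)phenyl]-3-[3,5-bis(benzyloxy)phenoxy]propanoyl]oxazolidin-2-one
Conditions: PPh3 (1.5 equiv), DIAD (1.5 equiv), toluene, 0 °C → rt
Reagents that add atoms: none
Why: Mitsunobu etherification, in which the oxyphosphonium ion of the benzylic alcohol is displaced by the phenoxide in an SN2 step (non-polar solvent, low temperature), so the 3S carbinol should become the 3R aryl ether by inversion while C2 is untouched.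

Step 4
Reactants: 8 (R)-4-benzyl-3-[(2R,3R)-2-(benzyloxy)-3-[3,4-bis(benzyloxy)phenyl]-3-[3,5-bis(benzyloxy)phenoxy]propanoyl]oxazolidin-2-one
Product: 10 (2R,3R)-2-(benzyloxy)-3-[3,4-bis(benzyloxy)phenyl]-3-[3,5-bis(benzyloxy)phenoxy]propanoic acid, via peroxy acid 9 (not isolated)
Conditions: LiOH, 30% H2O2, THF/H2O (3:1), 0 °C; then aq. Na2SO3; 1 M HCl to pH 3
Reagents that add atoms: hydrogen peroxide, OO (as LiOOH; supplies the hydroxyl oxygen of the acid)
Why: Hydroperoxide cleavage of the N-acyl oxazolidinone attacks the exocyclic carbonyl selectively and is only weakly basic, so C2 epimerisation and β-elimination of the aryloxide should not compete, and sulfite reduces the peroxy acid to the acid.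

Step 5
Reactants: 10 (2R,3R)-2-(benzyloxy)-3-[3,4-bis(benzyloxy)phenyl]-3-[3,5-bis(benzyloxy)phenoxy]propanoic acid
Product: 12 (2R,3R)-3,5,7-tris(benzyloxy)-2-[3,4-bis(benzyloxy)phenyl]chroman-4-one (penta-O-benzyl-(+)-taxifolin), via mixed trifluoroacetic anhydride 11 (not isolated)
Conditions: TFAA (1.3 equiv), CH2Cl2 (0.02 M), −20 → 0 °C; aq. NaHCO3 quench
Reagents that add atoms: trifluoroacetic anhydride, O=C(OC(=O)C(F)(F)F)C(F)(F)F (its CF3CO group is carried by intermediate 11 only and leaves as trifluoroacetate on ring closure)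
Why: TFAA turns the acid into mixed anhydride 11, whose acylium-like carbon is attacked by the ring carbon of the 3,5-bis(benzyloxy)phenyl ether that is ortho to the ether oxygen and para to a benzyloxy group; loss of a proton from the σ-complex gives the C4–C4a bond and the aryl ketone. The closest known reaction type is the intramolecular Friedel–Crafts acylation of 3-aryloxypropanoic acids to chroman-4-ones, here in its metal-free mixed-anhydride form, which a phloroglucinol-type ring should accept without a Lewis acid. Ring C closes in the 6-exo-trig mode at the acyl carbon, the C=O lying outside the new ring. No stereocentre is created: C2 and C3 come from steps 2 and 3, and the 2,3-trans (diequatorial) dihydroflavonol is the more stable isomer, so there is no driving force for epimerisation. Site selectivity needs no control because the two ortho carbons are equivalent by symmetry and the para carbon is out of reach; indanone closure onto ring B should lose to the far more nucleophilic triply oxygenated ring A and to the preference for six- over five-membered acylation. The benzylic C2–OAr bond and the α-benzyloxy acyl unit are protected by the absence of a metal Lewis acid, low temperature, high dilution and short contact time, which disfavour benzylic ionisation and decarbonylation.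

Step 6
Reactants: 12 (2R,3R)-3,5,7-tris(benzyloxy)-2-[3,4-bis(benzyloxy)phenyl]chroman-4-one
Product: 13 (2R,3R)-3,7-bis(benzyloxy)-2-[3,4-bis(benzyloxy)phenyl]-5-hydroxychroman-4-one
Conditions: BCl3 (1.1 equiv, 1 M in CH2Cl2), CH2Cl2, −78 °C; then MeOH, aq. NaHCO3
Reagents that add atoms: none
Why: Chelation-controlled Lewis-acid debenzylation, in which BCl3 bridges the C4 carbonyl and the peri O5 so that only this aryl benzyl ether is ionised (to benzyl chloride) at −78 °C, while the limited amount of reagent should spare the O7, O3′ and O4′ ethers and the slower-reacting alkyl ether at O3.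

Step 7
Reactants: 13 (2R,3R)-3,7-bis(benzyloxy)-2-[3,4-bis(benzyloxy)phenyl]-5-hydroxychroman-4-one
Product: 14 (2R,3S,4R)-3,7-bis(benzyloxy)-2-[3,4-bis(benzyloxy)phenyl]chromane-4,5-diol
Conditions: NaBH4 (3 equiv), THF/EtOH (1:1), 0 °C → rt
Reagents that add atoms: none
Why: Borohydride 1,2-reduction of the aryl ketone, where axial hydride delivery should give mainly the 3,4-trans (4R) carbinol, a centre that step 8 removes so that either epimer serves.

Step 8
Reactants: 14 (2R,3S,4R)-3,7-bis(benzyloxy)-2-[3,4-bis(benzyloxy)phenyl]chromane-4,5-diol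
Product: 15 (2R,3S)-3,7-bis(benzyloxy)-2-[3,4-bis(benzyloxy)phenyl]chroman-5-ol
Conditions: Et3SiH (10 equiv), TFA (5 equiv), CH2Cl2, −40 → 0 °C
Reagents that add atoms: none
Why: Ionic hydrogenation, in which the C4 carbinol (ortho and para to ring-A oxygens) ionises to a benzylic cation/o-quinone methide that is captured by hydride from the excess silane, with C2 and C3 not involved.

Step 9
Reactants: 15 (2R,3S)-3,7-bis(benzyloxy)-2-[3,4-bis(benzyloxy)phenyl]chroman-5-ol; 16 3,4,5-tris(benzyloxy)benzoic acid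
Product: 17 (2R,3S)-3,7-bis(benzyloxy)-2-[3,4-bis(benzyloxy)phenyl]chroman-5-yl 3,4,5-tris(benzyloxy)benzoate
Conditions: EDC·HCl (1.5 equiv), DMAP (0.3 equiv), CH2Cl2, rt
Reagents that add atoms: none
Why: Steglich esterification, site-specific because the C5 phenol is the only free hydroxyl in 15.

Step 10
Reactants: 17 (2R,3S)-3,7-bis(benzyloxy)-2-[3,4-bis(benzyloxy)phenyl]chroman-5-yl 3,4,5-tris(benzyloxy)benzoate
Product: 18 (2R,3S)-2-(3,4-dihydroxyphenyl)-3,7-dihydroxychroman-5-yl 3,4,5-trihydroxybenzoate ((+)-catechin 5-O-gallate)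
Conditions: H2 (1 atm), 20% Pd(OH)2/C, THF/MeOH (1:1), rt
Reagents that add atoms: none
Why: Catalytic hydrogenolysis should cleave all seven benzyl ethers under neutral conditions that leave the aryl gallate ester, the C2–O1 bond and both stereocentres intact.

**Compound list**

1 | (R)-4-benzyl-2-oxazolidinone | O=C1OC[C@@H](Cc2ccccc2)N1 | starting material
2 | (benzyloxy)acetyl chloride | O=C(Cl)COCc1ccccc1 | starting material
3 | (R)-4-benzyl-3-[(benzyloxy)acetyl]oxazolidin-2-one | O=C(COCc1ccccc1)N1C(=O)OC[C@H]1Cc1ccccc1 | intermediate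
4 | 3,4-bis(benzyloxy)benzaldehyde | O=Cc1ccc(OCc2ccccc2)c(OCc2ccccc2)c1 | starting material
5 | (R)-4-benzyl-3-[(Z)-2-(benzyloxy)-1-[(dibutylboranyl)oxy]ethenyl]oxazolidin-2-one | CCCCB(CCCC)O/C(=C\OCc1ccccc1)N1C(=O)OC[C@H]1Cc1ccccc1 | intermediate (not isolated)
6 | (R)-4-benzyl-3-[(2R,3S)-2-(benzyloxy)-3-[3,4-bis(benzyloxy)phenyl]-3-hydroxypropanoyl]oxazolidin-2-one | O=C([C@H](OCc1ccccc1)[C@@H](O)c1ccc(OCc2ccccc2)c(OCc2ccccc2)c1)N1C(=O)OC[C@H]1Cc1ccccc1 | intermediate
7 | 3,5-bis(benzyloxy)phenol | Oc1cc(OCc2ccccc2)cc(OCc2ccccc2)c1 | starting material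
8 | (R)-4-benzyl-3-[(2R,3R)-2-(benzyloxy)-3-[3,4-bis(benzyloxy)phenyl]-3-[3,5-bis(benzyloxy)phenoxy]propanoyl]oxazolidin-2-one | O=C([C@H](OCc1ccccc1)[C@@H](c1ccc(OCc2ccccc2)c(OCc2ccccc2)c1)Oc1cc(OCc2ccccc2)cc(OCc2ccccc2)c1)N1C(=O)OC[C@H]1Cc1ccccc1 | intermediate
9 | (2R,3R)-2-(benzyloxy)-3-[3,4-bis(benzyloxy)phenyl]-3-[3,5-bis(benzyloxy)phenoxy]propaneperoxoic acid | OOC(=O)[C@H](OCc1ccccc1)[C@@H](c1ccc(OCc2ccccc2)c(OCc2ccccc2)c1)Oc1cc(OCc2ccccc2)cc(OCc2ccccc2)c1 | intermediate (not isolated)
10 | (2R,3R)-2-(benzyloxy)-3-[3,4-bis(benzyloxy)phenyl]-3-[3,5-bis(benzyloxy)phenoxy]propanoic acid | OC(=O)[C@H](OCc1ccccc1)[C@@H](c1ccc(OCc2ccccc2)c(OCc2ccccc2)c1)Oc1cc(OCc2ccccc2)cc(OCc2ccccc2)c1 | intermediate (key-step precursor)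
11 | mixed anhydride of 10 with trifluoroacetic acid | O=C(OC(=O)C(F)(F)F)[C@H](OCc1ccccc1)[C@@H](c1ccc(OCc2ccccc2)c(OCc2ccccc2)c1)Oc1cc(OCc2ccccc2)cc(OCc2ccccc2)c1 | intermediate (not isolated)
12 | (2R,3R)-3,5,7-tris(benzyloxy)-2-[3,4-bis(benzyloxy)phenyl]chroman-4-one | O=C1[C@H](OCc2ccccc2)[C@@H](c2ccc(OCc3ccccc3)c(OCc3ccccc3)c2)Oc2cc(OCc3ccccc3)cc(OCc3ccccc3)c21 | intermediate (key-step product)
13 | (2R,3R)-3,7-bis(benzyloxy)-2-[3,4-bis(benzyloxy)phenyl]-5-hydroxychroman-4-one | O=C1[C@H](OCc2ccccc2)[C@@H](c2ccc(OCc3ccccc3)c(OCc3ccccc3)c2)Oc2cc(OCc3ccccc3)cc(O)c21 | intermediate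
14 | (2R,3S,4R)-3,7-bis(benzyloxy)-2-[3,4-bis(benzyloxy)phenyl]chromane-4,5-diol (expected major C4 epimer) | O[C@H]1[C@H](OCc2ccccc2)[C@@H](c2ccc(OCc3ccccc3)c(OCc3ccccc3)c2)Oc2cc(OCc3ccccc3)cc(O)c21 | intermediate
15 | (2R,3S)-3,7-bis(benzyloxy)-2-[3,4-bis(benzyloxy)phenyl]chroman-5-ol | Oc1cc(OCc2ccccc2)cc2c1C[C@H](OCc1ccccc1)[C@@H](c1ccc(OCc3ccccc3)c(OCc3ccccc3)c1)O2 | intermediate
16 | 3,4,5-tris(benzyloxy)benzoic acid | OC(=O)c1cc(OCc2ccccc2)c(OCc2ccccc2)c(OCc2ccccc2)c1 | starting material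
17 | (2R,3S)-3,7-bis(benzyloxy)-2-[3,4-bis(benzyloxy)phenyl]chroman-5-yl 3,4,5-tris(benzyloxy)benzoate | O=C(Oc1cc(OCc2ccccc2)cc2c1C[C@H](OCc1ccccc1)[C@@H](c1ccc(OCc3ccccc3)c(OCc3ccccc3)c1)O2)c1cc(OCc2ccccc2)c(OCc2ccccc2)c(OCc2ccccc2)c1 | intermediate
18 | (+)-catechin 5-O-gallate | O=C(Oc1cc(O)cc2c1C[C@H](O)[C@@H](c1ccc(O)c(O)c1)O2)c1cc(O)c(O)c(O)c1 | target

**Step count**

Total steps: 10. Longest linear sequence: 10 steps (1 → 3 → 6 → 8 → 10 → 12 → 13 → 14 → 15 → 17 → 18).

**Steps most likely to fail**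

1. Step 5 (Friedel–Crafts closure). The trifluoroacetic acid released may ionise the electron-rich benzylic C–OAr bond, which would cause loss of the phenol, epimerisation or an O-to-C benzyl shift. The α-benzyloxy acyl cation may also lose CO, or the arene may be trifluoroacetylated before it cyclises. The fallback forms the same C4–C4a bond with reversed polarity by a Parham cyclisation, setting out from 6 and returning at 12. Phenol 7 is ortho-iodinated (NIS, CH2Cl2, low temperature) to 3,5-bis(benzyloxy)-2-iodophenol F1. Mitsunobu coupling of F1 with 6 as in step 3 should give (R)-4-benzyl-3-[(2R,3R)-2-(benzyloxy)-3-[3,4-bis(benzyloxy)phenyl]-3-[3,5-bis(benzyloxy)-2-iodophenoxy]propanoyl]oxazolidin-2-one F2. LiOOH cleavage as in step 4 gives (2R,3R)-2-(benzyloxy)-3-[3,4-bis(benzyloxy)phenyl]-3-[3,5-bis(benzyloxy)-2-iodophenoxy]propanoic acid F3. Treatment with n-BuLi (2.2 equiv) in THF at −100 °C deprotonates the acid and effects iodine–lithium exchange; the aryllithium is acylated by the lithium carboxylate, and aqueous work-up should release chromanone 12 with no acid present at any stage.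

2. Step 3 (Mitsunobu etherification). The activated β-hydroxy imide may dehydrate to the α-benzyloxycinnamoyl imide. Inversion may be eroded through a benzylic ion pair, or the ambident phenol may be alkylated on carbon. The fallback forms the benzylic C–O bond by base-mediated anti-opening of a glycidate, setting out from 4 and 7 and returning at 10. Horner–Wadsworth–Emmons olefination of 4 with trimethyl phosphonoacetate gives methyl (E)-3-[3,4-bis(benzyloxy)phenyl]prop-2-enoate F4. Chiral-ketone/Oxone (dioxirane) epoxidation, with the catalyst enantiomer chosen for this sense, gives methyl (2R,3S)-3-[3,4-bis(benzyloxy)phenyl]oxirane-2-carboxylate F5. The caesium phenoxide of 7 (Cs2CO3, DMF) should open F5 at the benzylic carbon with inversion to methyl (2R,3R)-3-[3,4-bis(benzyloxy)phenyl]-3-[3,5-bis(benzyloxy)phenoxy]-2-hydroxypropanoate F6. Benzylation with Ag2O and BnBr gives methyl (2R,3R)-2-(benzyloxy)-3-[3,4-bis(benzyloxy)phenyl]-3-[3,5-bis(benzyloxy)phenoxy]propanoate F7, and Me3SnOH in 1,2-dichloroethane hydrolyses the ester to acid 10.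

3. Step 8 (ionic deoxygenation at C4). Under acid the C4 cation may be intercepted by the nucleophilic ring A of a second molecule, giving procyanidin-type self-condensation, or the pyran ring may open at the benzylic C2–O1 bond. The fallback removes the C4 oxygen under basic conditions through an o-quinone methide, setting out from 13 and returning at 15 (it replaces steps 7 and 8). Ketone 13 is acylated on O5 (ClCO2Et, Et3N, THF, 0 °C) to (2R,3R)-3,7-bis(benzyloxy)-2-[3,4-bis(benzyloxy)phenyl]-4-oxochroman-5-yl ethyl carbonate F8. NaBH4 in aqueous THF reduces the ketone; the carbonate then shifts to the C4 alkoxide and is expelled, and the resulting o-quinone methide is reduced by a second hydride to give 15 directly.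

**Further compounds**

F1 | step 5 | 3,5-bis(benzyloxy)-2-iodophenol | Oc1cc(OCc2ccccc2)cc(OCc2ccccc2)c1I
F2 | step 5 | (R)-4-benzyl-3-[(2R,3R)-2-(benzyloxy)-3-[3,4-bis(benzyloxy)phenyl]-3-[3,5-bis(benzyloxy)-2-iodophenoxy]propanoyl]oxazolidin-2-one | O=C([C@H](OCc1ccccc1)[C@@H](c1ccc(OCc2ccccc2)c(OCc2ccccc2)c1)Oc1cc(OCc2ccccc2)cc(OCc2ccccc2)c1I)N1C(=O)OC[C@H]1Cc1ccccc1
F3 | step 5 | (2R,3R)-2-(benzyloxy)-3-[3,4-bis(benzyloxy)phenyl]-3-[3,5-bis(benzyloxy)-2-iodophenoxy]propanoic acid | OC(=O)[C@H](OCc1ccccc1)[C@@H](c1ccc(OCc2ccccc2)c(OCc2ccccc2)c1)Oc1cc(OCc2ccccc2)cc(OCc2ccccc2)c1I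
F4 | step 3 | methyl (E)-3-[3,4-bis(benzyloxy)phenyl]prop-2-enoate | COC(=O)/C=C/c1ccc(OCc2ccccc2)c(OCc2ccccc2)c1
F5 | step 3 | methyl (2R,3S)-3-[3,4-bis(benzyloxy)phenyl]oxirane-2-carboxylate | COC(=O)[C@@H]1O[C@H]1c1ccc(OCc2ccccc2)c(OCc2ccccc2)c1
F6 | step 3 | methyl (2R,3R)-3-[3,4-bis(benzyloxy)phenyl]-3-[3,5-bis(benzyloxy)phenoxy]-2-hydroxypropanoate | COC(=O)[C@H](O)[C@@H](c1ccc(OCc2ccccc2)c(OCc2ccccc2)c1)Oc1cc(OCc2ccccc2)cc(OCc2ccccc2)c1
F7 | step 3 | methyl (2R,3R)-2-(benzyloxy)-3-[3,4-bis(benzyloxy)phenyl]-3-[3,5-bis(benzyloxy)phenoxy]propanoate | COC(=O)[C@H](OCc1ccccc1)[C@@H](c1ccc(OCc2ccccc2)c(OCc2ccccc2)c1)Oc1cc(OCc2ccccc2)cc(OCc2ccccc2)c1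
F8 | step 8 | (2R,3R)-3,7-bis(benzyloxy)-2-[3,4-bis(benzyloxy)phenyl]-4-oxochroman-5-yl ethyl carbonate | CCOC(=O)Oc1cc(OCc2ccccc2)cc2c1C(=O)[C@H](OCc1ccccc1)[C@@H](c1ccc(OCc3ccccc3)c(OCc3ccccc3)c1)O2
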